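**Strategy**

Everything rests on disconnecting the bond between C3 of the benzofuran and the carbonyl carbon of the 2,4-dihydroxybenzoyl group. The O1–C2=C3 enol ether of the furan ring, with that ketone on C3, is read as an alkyne that has taken up a phenol oxygen and an acyl group. A palladium-catalysed carbonylative annulation of an o-alkynylphenol with a 2,4-dialkoxyphenyl iodide and CO thus closes the furan ring and attaches the aroyl group to C3 in one operation. The precursor is a 3-(arylethynyl)-4-hydroxybenzaldehyde; its formyl group later grows into the C5 side chain, and all five phenols travel as benzyl ethers.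

Key step: step 3

Assumption: 4-hydroxy-3-iodobenzaldehyde, 1-(benzyloxy)-4-ethynylbenzene, 1,3-bis(benzyloxy)benzene and 2',4'-bis(benzyloxy)acetophenone are taken as catalogue compounds; the target has no stereocenter, so no stereocontrol is needed.

**Route**

Step 1
Reactants: 1 4-hydroxy-3-iodobenzaldehyde; 2 1-(benzyloxy)-4-ethynylbenzene
Product: 3 3-{[4-(benzyloxy)phenyl]ethynyl}-4-hydroxybenzaldehyde
Conditions: PdCl2(PPh3)2 (2 mol%), CuI (4 mol%), Et3N, THF, rt, Ar
Reagents that add atoms: none
Why: Sonogashira coupling of the aryl iodide with the terminal alkyne runs at room temperature, where the o-alkynylphenol should persist without closing to the benzofuran, so the phenol needs no protection.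

Step 2
Reactants: 4 1,3-bis(benzyloxy)benzene
Product: 5 2,4-bis(benzyloxy)-1-iodobenzene
Conditions: NIS (1.05 equiv), TFA (cat.), MeCN, 0 °C to rt
Reagents that add atoms: N-iodosuccinimide, O=C1CCC(=O)N1I
Why: Electrophilic aromatic iodination with acid-activated NIS should go to C4 of the resorcinol diether, para to one benzyloxy group and ortho to the other, while C2 between the two ethers is shielded.

Step 3
Reactants: 3 3-{[4-(benzyloxy)phenyl]ethynyl}-4-hydroxybenzaldehyde; 5 2,4-bis(benzyloxy)-1-iodobenzene
Product: 7 3-[2,4-bis(benzyloxy)benzoyl]-2-[4-(benzyloxy)phenyl]-1-benzofuran-5-carbaldehyde, via aroylpalladium iodide 6 (not isolated)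
Conditions: CO (1 atm, balloon), Pd(PPh3)4 (5 mol%), K2CO3 (3 equiv), MeCN, 45 °C
Reagents that add atoms: carbon monoxide, [C-]#[O+]
Why: Zerovalent palladium inserts into the C–I bond of 5 and takes up CO to give aroylpalladium iodide 6, which binds the alkyne of 3 as a π-acid. The phenoxide of 3 then attacks the distal alkyne carbon anti to palladium, closing the furan ring at O1–C2 in a 5-endo-dig mode and leaving divalent palladium, still carrying the aroyl group, on the future C3. Reductive elimination forms the C3–C(=O) bond and returns zerovalent palladium. The closest known reaction type is the palladium-catalysed carbonylative annulation of o-alkynylphenols with aryl iodides to 2-substituted 3-aroylbenzofurans. No stereocenter is formed; the step needs CO insertion to outrun direct aryl transfer, plain cycloisomerisation to the 3-unsubstituted benzofuran and O-aroylation of the phenoxide, which the readily migrating electron-rich 2,4-dialkoxyphenyl group, the CO atmosphere, the mild carbonate base and the low temperature should secure. Regiochemistry is fixed by the substrate, because the ortho placement of OH and alkyne allows only the closure that puts oxygen on the aryl-bearing carbon and the acyl group on C3.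

Step 4
Reactants: 7 3-[2,4-bis(benzyloxy)benzoyl]-2-[4-(benzyloxy)phenyl]-1-benzofuran-5-carbaldehyde; 8 2',4'-bis(benzyloxy)acetophenone
Product: 10 (E)-3-{3-[2,4-bis(benzyloxy)benzoyl]-2-[4-(benzyloxy)phenyl]-1-benzofuran-5-yl}-1-[2,4-bis(benzyloxy)phenyl]prop-2-en-1-one, via racemic aldol adduct 9 (not isolated)
Conditions: KOH (aq.), EtOH–THF, rt
Reagents that add atoms: none
Why: Claisen–Schmidt condensation of the non-enolisable aldehyde 7 with the methyl ketone 8 gives aldol 9, which loses water by E1cB elimination to the conjugated enone; the aldol stereocenter is destroyed and the E geometry is the thermodynamic one.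

Step 5
Reactants: 10 (E)-3-{3-[2,4-bis(benzyloxy)benzoyl]-2-[4-(benzyloxy)phenyl]-1-benzofuran-5-yl}-1-[2,4-bis(benzyloxy)phenyl]prop-2-en-1-one
Product: 12 Isolophirone C, via pentabenzyl dihydrochalcone 11 (not isolated)
Conditions: H2 (1 atm), 10% Pd/C, EtOAc–MeOH, rt
Reagents that add atoms: none
Why: Catalytic hydrogenation should saturate the enone C=C first and then cleave the five benzyl aryl ethers by hydrogenolysis, while the tetrasubstituted C2=C3 bond of the benzofuran and the two aryl ketones, deactivated by hydrogen bonds from the freed ortho hydroxyls, should persist; no stereocenter is present.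

**Compound list**

1 | 4-hydroxy-3-iodobenzaldehyde | O=Cc1ccc(O)c(I)c1 | starting material
2 | 1-(benzyloxy)-4-ethynylbenzene | C#Cc1ccc(OCc2ccccc2)cc1 | starting material
3 | 3-{[4-(benzyloxy)phenyl]ethynyl}-4-hydroxybenzaldehyde | O=Cc1ccc(O)c(C#Cc2ccc(OCc3ccccc3)cc2)c1 | intermediate
4 | 1,3-bis(benzyloxy)benzene | c1ccc(COc2cccc(OCc3ccccc3)c2)cc1 | starting material
5 | 2,4-bis(benzyloxy)-1-iodobenzene | Ic1ccc(OCc2ccccc2)cc1OCc1ccccc1 | intermediate
6 | [2,4-bis(benzyloxy)benzoyl]palladium iodide (divalent palladium; the two PPh3 ligands are not drawn) | O=C(c1ccc(OCc2ccccc2)cc1OCc1ccccc1)[Pd]I | intermediate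
7 | 3-[2,4-bis(benzyloxy)benzoyl]-2-[4-(benzyloxy)phenyl]-1-benzofuran-5-carbaldehyde | O=Cc1ccc2oc(-c3ccc(OCc4ccccc4)cc3)c(C(=O)c3ccc(OCc4ccccc4)cc3OCc3ccccc3)c2c1 | intermediate
8 | 2',4'-bis(benzyloxy)acetophenone, i.e. 1-[2,4-bis(benzyloxy)phenyl]ethan-1-one | CC(=O)c1ccc(OCc2ccccc2)cc1OCc1ccccc1 | starting material
9 | 3-{3-[2,4-bis(benzyloxy)benzoyl]-2-[4-(benzyloxy)phenyl]-1-benzofuran-5-yl}-1-[2,4-bis(benzyloxy)phenyl]-3-hydroxypropan-1-one (racemic) | O=C(CC(O)c1ccc2oc(-c3ccc(OCc4ccccc4)cc3)c(C(=O)c3ccc(OCc4ccccc4)cc3OCc3ccccc3)c2c1)c1ccc(OCc2ccccc2)cc1OCc1ccccc1 | intermediate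
10 | (E)-3-{3-[2,4-bis(benzyloxy)benzoyl]-2-[4-(benzyloxy)phenyl]-1-benzofuran-5-yl}-1-[2,4-bis(benzyloxy)phenyl]prop-2-en-1-one | O=C(/C=C/c1ccc2oc(-c3ccc(OCc4ccccc4)cc3)c(C(=O)c3ccc(OCc4ccccc4)cc3OCc3ccccc3)c2c1)c1ccc(OCc2ccccc2)cc1OCc1ccccc1 | intermediate
11 | 3-{3-[2,4-bis(benzyloxy)benzoyl]-2-[4-(benzyloxy)phenyl]-1-benzofuran-5-yl}-1-[2,4-bis(benzyloxy)phenyl]propan-1-one | O=C(CCc1ccc2oc(-c3ccc(OCc4ccccc4)cc3)c(C(=O)c3ccc(OCc4ccccc4)cc3OCc3ccccc3)c2c1)c1ccc(OCc2ccccc2)cc1OCc1ccccc1 | intermediate
12 | Isolophirone C, 3-[3-(2,4-dihydroxybenzoyl)-2-(4-hydroxyphenyl)-1-benzofuran-5-yl]-1-(2,4-dihydroxyphenyl)propan-1-one (achiral) | O=C(CCc1ccc2oc(-c3ccc(O)cc3)c(C(=O)c3ccc(O)cc3O)c2c1)c1ccc(O)cc1O | target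

**Step count**

Total: 5 steps. Longest linear sequence: 4 steps (steps 1, 3, 4, 5); step 2 is a one-step side branch.

**Steps most likely to fail**

Step 3. CO insertion or acyl transfer may lose against direct cyclisation of the alkynylphenol, direct aryl transfer or O-aroylation of the phenoxide. The fallback separates ring closure from acylation. Compound 3 is iodocyclised (I2, NaHCO3, MeCN, rt) to 2-[4-(benzyloxy)phenyl]-3-iodo-1-benzofuran-5-carbaldehyde F1. Compound 5 is converted by iodine–magnesium exchange (iPrMgCl·LiCl, THF, −20 °C), B(OMe)3 and aqueous acid work-up into 2,4-bis(benzyloxy)phenylboronic acid F2. A carbonylative Suzuki–Miyaura coupling of F1 with F2 (CO 1 atm, PdCl2(PPh3)2, K2CO3, anisole, 80 °C) then gives 7, where the route is rejoined.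

Step 1. The acidic p-formylphenol may add to the new alkyne under the coupling conditions, a premature 5-endo closure to the 3-unsubstituted benzofuran. The fallback masks the nucleophile. Compound 1 is acetylated (Ac2O, pyridine, CH2Cl2) to 4-formyl-2-iodophenyl acetate F3. F3 is coupled with 2 (PdCl2(PPh3)2, CuI, Et3N, THF, rt) to 2-{[4-(benzyloxy)phenyl]ethynyl}-4-formylphenyl acetate F4. Brief methanolysis of the acetate (K2CO3, MeOH, 0 °C) returns to 3.

Step 5. Hydrogenation may over-reduce an aryl ketone or stall at partly benzylated stages. The fallback divides the two tasks and replaces hydrogenolysis by Lewis-acid ether cleavage. Compound 10 is reduced at the enone only with [(Ph3P)CuH]6 (toluene, rt, then aqueous work-up) to 11, which is isolated. Compound 11 is debenzylated with BCl3 and pentamethylbenzene (CH2Cl2, −78 °C) to 12.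

**Further compounds**

F1 | step 3 | 2-[4-(benzyloxy)phenyl]-3-iodo-1-benzofuran-5-carbaldehyde | O=Cc1ccc2oc(-c3ccc(OCc4ccccc4)cc3)c(I)c2c1
F2 | step 3 | 2,4-bis(benzyloxy)phenylboronic acid | OB(O)c1ccc(OCc2ccccc2)cc1OCc1ccccc1
F3 | step 1 | 4-formyl-2-iodophenyl acetate | CC(=O)Oc1ccc(C=O)cc1I
F4 | step 1 | 2-{[4-(benzyloxy)phenyl]ethynyl}-4-formylphenyl acetate | CC(=O)Oc1ccc(C=O)cc1C#Cc1ccc(OCc2ccccc2)cc1
F0 | step 5 | none | none
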